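The oxane ring is closed at its O1–C6 bond. Ring carbon C5 carries two CH2 groups, C6 and the first side-chain carbon, and is therefore treated as C3 of an oxetane. In one acid-catalysed operation the C2 hydroxyl opens the oxetane (6-exo-tet): this forms the O1–C6 bond, sets C5 trans to C2 by selection between the two diastereotopic CH2 groups, and frees the other CH2 as CH2OH for chain extension. The precursor is the oxetane-bearing Morita–Baylis–Hillman adduct methyl (3R)-3-hydroxy-2-methylidene-5-(oxetan-3-yl)pentanoate. The side chain is then attached by B-alkyl Suzuki coupling to an (E)-vinyl iodide.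

Key step: step 4

Assumption: in step 8 the ligand (S)-N-[2-(4-isopropyl-4,5-dihydro-1,3-oxazol-2-yl)-6-methylphenyl]methanesulfonamide is taken to deliver the (5R)-alcohol; if MTPA ester analysis of a trial run shows the opposite sense, its enantiomer is used.

Step 1
Reactants: 1 3-iodooxetane; 2 acrolein (prop-2-enal)
Product: 3 3-(oxetan-3-yl)propanal
Conditions: (Me3Si)3SiH, AIBN (cat.), PhMe, 70 °C, slow addition of the silane
Reagents that add atoms: none
Why: Giese radical conjugate addition, in which the silyl radical abstracts iodine, the nucleophilic oxetan-3-yl radical adds to the terminal carbon of acrolein and the resulting α-formyl radical is reduced by Si–H, all under neutral conditions that leave the oxetane closed.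

Step 2
Reactants: 3 3-(oxetan-3-yl)propanal; 4 1,1,1,3,3,3-hexafluoropropan-2-yl prop-2-enoate
Product: 5 1,1,1,3,3,3-hexafluoropropan-2-yl (3R)-3-hydroxy-2-methylidene-5-(oxetan-3-yl)pentanoate
Conditions: β-isocupreidine (10 mol%), DMF, −55 °C
Reagents that add atoms: none
Why: Asymmetric Morita–Baylis–Hillman reaction, in which the quinuclidine nitrogen adds to the activated acrylate and the phenolic OH of the catalyst organises the aldol step so that the (3R)-carbinol should form, while material of the opposite sense is drained into a dioxanone that is removed by chromatography.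

Step 3
Reactants: 5 hexafluoroisopropyl ester from step 2
Product: 6 methyl (3R)-3-hydroxy-2-methylidene-5-(oxetan-3-yl)pentanoate
Conditions: NaOMe (cat.), MeOH, 0 °C
Reagents that add atoms: methanol, CO
Why: Transesterification of the activated fluoroalkyl ester to the robust methyl ester, run on purified 5 so that no dioxanone of opposite configuration is methanolysed into the product; the carbinol centre and the base-stable oxetane are not touched.

Step 4
Reactants: 6 methyl (3R)-3-hydroxy-2-methylidene-5-(oxetan-3-yl)pentanoate
Product: 7 methyl 2-[(2R,5R)-5-(hydroxymethyl)oxan-2-yl]prop-2-enoate (2,5-trans)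
Conditions: (±)-camphorsulfonic acid (10 mol%), CH2Cl2 (0.01 M), 0 °C to rt
Reagents that add atoms: none
Why: Protonation of the oxetane oxygen makes both ring CH2 carbons electrophilic, and the C3 hydroxyl opens the ring by backside attack on one of them, a 6-exo-tet closure that forms the O–CH2 bond of the oxane and leaves the other CH2 as CH2OH. The closest known reaction type is the Brønsted- or Lewis-acid-catalysed intramolecular ring opening of 3-substituted oxetanes by a tethered alcohol, an established route to tetrahydrofurans, oxanes and 1,4-dioxanes. C2 of the oxane (R) is carried over unchanged from the Morita–Baylis–Hillman adduct, and the new centre C5 is fixed by which of the two diastereotopic oxetane CH2 groups is attacked. Because the leaving oxygen must stay anti to the incoming one, the departing CH2–O arm has to lie anti to O1 across C5–C6, that is equatorial on the forming chair, so the two closures differ only in whether the acrylate group at C2 is equatorial (2,5-trans, wanted) or axial (2,5-cis). The step needs this group selection and ring closure in preference to intermolecular opening; the first should be secured by the strong equatorial preference of a substituent next to the ring oxygen and the second by high dilution. The acrylate ester is inert to the catalytic acid, and the primary alcohol that is released has no second oxetane to attack within the molecule.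

Step 5
Reactants: 7 methyl 2-[(2R,5R)-5-(hydroxymethyl)oxan-2-yl]prop-2-enoate
Product: 8 methyl 2-[(2R,5S)-5-formyloxan-2-yl]prop-2-enoate
Conditions: Dess–Martin periodinane, CH2Cl2, 0 °C to rt
Reagents that add atoms: none
Why: Dess–Martin oxidation of the primary alcohol to the aldehyde under non-basic conditions, which should avoid epimerisation at C5 and β-alkoxide elimination and leaves the acrylate untouched.

Step 6
Reactants: 8 methyl 2-[(2R,5S)-5-formyloxan-2-yl]prop-2-enoate
Product: 9 methyl 2-[(2R,5R)-5-ethenyloxan-2-yl]prop-2-enoate
Conditions: Ph3PCH3Br, KN(SiMe3)2, THF, −78 °C; then 8, −78 °C to 0 °C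
Reagents that add atoms: methyltriphenylphosphonium bromide, C[P+](c1ccccc1)(c1ccccc1)c1ccccc1.[Br-]
Why: Wittig methylenation, in which the aldehyde reacts with the ylide at low temperature far faster than the methyl ester or the 2-substituted acrylate, so that the C5 configuration should be retained.

Step 7
Reactants: 10 6-methylhept-5-en-2-one
Product: 12 6-methylhepta-1,5-dien-2-yl trifluoromethanesulfonate, via lithium enolate 11 (not isolated)
Conditions: LiN(iPr)2, THF, −78 °C; then PhNTf2, −78 °C to 0 °C
Reagents that add atoms: N-phenyl-bis(trifluoromethanesulfonimide), O=S(=O)(N(c1ccccc1)S(=O)(=O)C(F)(F)F)C(F)(F)F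
Why: Kinetic deprotonation of the methyl ketone at the methyl group followed by O-sulfonylation of the terminal enolate gives the 1-alken-2-yl triflate (enol triflate formation).

Step 8
Reactants: 12 6-methylhepta-1,5-dien-2-yl trifluoromethanesulfonate; 13 pent-4-ynal
Product: 14 (5R)-10-methyl-6-methylideneundec-9-en-1-yn-5-ol
Conditions: CrCl2 (10 mol%), (S)-oxazoline–sulfonamide ligand (11 mol%), proton sponge (11 mol%), NiCl2·(2,9-dimethyl-1,10-phenanthroline) (2 mol%), Mn, Cp2ZrCl2, LiCl, MeCN, rt
Reagents that add atoms: none
Why: Catalytic asymmetric Nozaki–Hiyama–Kishi coupling, in which zerovalent nickel inserts into the C–OTf bond, the alkenyl group passes to trivalent chromium carrying the chiral sulfonamide ligand and this complex adds to one face of the aldehyde to set the (5R)-carbinol, while Mn returns chromium to the divalent state and Cp2ZrCl2 releases the chromium alkoxide; the terminal alkyne is tolerated.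

Step 9
Reactants: 14 (5R)-10-methyl-6-methylideneundec-9-en-1-yn-5-ol
Product: 16 (1E,5R)-1-iodo-2,10-dimethyl-6-methylideneundeca-1,9-dien-5-ol, via alkenylalane 15 (not isolated)
Conditions: AlMe3 (3.5 equiv), Cp2ZrCl2 (0.3 equiv), CH2Cl2, 0 °C to rt; then I2, THF, −30 °C; aq. NaHCO3/Na2S2O3 work-up
Reagents that add atoms: trimethylaluminium, C[Al](C)C; iodine, II
Why: Zirconium-catalysed Negishi carboalumination adds methyl and aluminium syn across the terminal alkyne (methyl to the internal carbon) and iodinolysis proceeds with retention to give the (E)-vinyl iodide; the alcohol is masked in the flask as its aluminium alkoxide and the 1,1-disubstituted and trisubstituted alkenes do not react under these conditions.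

Step 10
Reactants: 9 methyl 2-[(2R,5R)-5-ethenyloxan-2-yl]prop-2-enoate; 16 (1E,5R)-1-iodo-2,10-dimethyl-6-methylideneundeca-1,9-dien-5-ol
Product: 18 methyl 2-[(2R,5S)-5-[(3E,7R)-7-hydroxy-4,12-dimethyl-8-methylidenetrideca-3,11-dien-1-yl]oxan-2-yl]prop-2-enoate, via B-alkyl-9-BBN borane 17 (not isolated)
Conditions: 9-BBN, THF, 0 °C to rt; then 16, Pd(dppf)Cl2 (5 mol%), AsPh3, Cs2CO3, DMF/THF/H2O, rt
Reagents that add atoms: none
Why: 9-BBN should hydroborate the monosubstituted vinyl group at its terminus in preference to the electron-poor acrylate, and the B-alkyl Suzuki–Miyaura coupling with zerovalent palladium joins the primary alkyl group to the vinyl iodide with retention of the (E) geometry in the presence of the free alcohol and the ester.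

Step 11
Reactants: 18 methyl ester from step 10
Product: 19 2-[(2R,5S)-5-[(3E,7R)-7-hydroxy-4,12-dimethyl-8-methylidenetrideca-3,11-dien-1-yl]oxan-2-yl]prop-2-enoic acid (target)
Conditions: LiOH, THF/H2O (3:1), 0 °C to rt; then 0.5 M HCl to pH 4, 0 °C
Reagents that add atoms: lithium hydroxide, [Li+].[OH-]
Why: Saponification of the methyl ester by acyl substitution, with no stereocentre at risk, and with methanol-free base and mild acidification to spare the acrylate and the allylic alcohol.

Compound list
1 | 3-iodooxetane | IC1COC1 | starting material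
2 | acrolein (prop-2-enal) | C=CC=O | starting material
3 | 3-(oxetan-3-yl)propanal | O=CCCC1COC1 | intermediate
4 | 1,1,1,3,3,3-hexafluoropropan-2-yl prop-2-enoate | C=CC(=O)OC(C(F)(F)F)C(F)(F)F | starting material
5 | 1,1,1,3,3,3-hexafluoropropan-2-yl (3R)-3-hydroxy-2-methylidene-5-(oxetan-3-yl)pentanoate | C=C([C@H](O)CCC1COC1)C(=O)OC(C(F)(F)F)C(F)(F)F | intermediate
6 | methyl (3R)-3-hydroxy-2-methylidene-5-(oxetan-3-yl)pentanoate | COC(=O)C(=C)[C@H](O)CCC1COC1 | intermediate
7 | methyl 2-[(2R,5R)-5-(hydroxymethyl)oxan-2-yl]prop-2-enoate | OC[C@H]1CC[C@H](C(=C)C(=O)OC)OC1 | intermediate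
8 | methyl 2-[(2R,5S)-5-formyloxan-2-yl]prop-2-enoate | O=C[C@H]1CC[C@H](C(=C)C(=O)OC)OC1 | intermediate
9 | methyl 2-[(2R,5R)-5-ethenyloxan-2-yl]prop-2-enoate | C=C[C@H]1CC[C@H](C(=C)C(=O)OC)OC1 | intermediate
10 | 6-methylhept-5-en-2-one | CC(=O)CCC=C(C)C | starting material
11 | lithium 6-methylhepta-1,5-dien-2-olate (not isolated) | [Li+].[O-]C(=C)CCC=C(C)C | intermediate
12 | 6-methylhepta-1,5-dien-2-yl trifluoromethanesulfonate | C=C(CCC=C(C)C)OS(=O)(=O)C(F)(F)F | intermediate
13 | pent-4-ynal | O=CCCC#C | starting material
14 | (5R)-10-methyl-6-methylideneundec-9-en-1-yn-5-ol | C=C(CCC=C(C)C)[C@H](O)CCC#C | intermediate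
15 | [(1E,5R)-5-(dimethylalumanyloxy)-2,10-dimethyl-6-methylideneundeca-1,9-dien-1-yl]dimethylalumane (not isolated) | C=C(CCC=C(C)C)[C@H](O[Al](C)C)CC/C(C)=C/[Al](C)C | intermediate
16 | (1E,5R)-1-iodo-2,10-dimethyl-6-methylideneundeca-1,9-dien-5-ol | C=C(CCC=C(C)C)[C@H](O)CC/C(C)=C/I | intermediate
17 | methyl 2-[(2R,5S)-5-[2-(9-borabicyclo[3.3.1]nonan-9-yl)ethyl]oxan-2-yl]prop-2-enoate (not isolated) | C1CCC2CCCC1B2CC[C@H]1CC[C@H](C(=C)C(=O)OC)OC1 | intermediate
18 | methyl 2-[(2R,5S)-5-[(3E,7R)-7-hydroxy-4,12-dimethyl-8-methylidenetrideca-3,11-dien-1-yl]oxan-2-yl]prop-2-enoate | C=C(CCC=C(C)C)[C@H](O)CC/C(C)=C/CC[C@H]1CC[C@H](C(=C)C(=O)OC)OC1 | intermediate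
19 | 2-[(2R,5S)-5-[(3E,7R)-7-hydroxy-4,12-dimethyl-8-methylidenetrideca-3,11-dien-1-yl]oxan-2-yl]prop-2-enoic acid | C=C(CCC=C(C)C)[C@H](O)CC/C(C)=C/CC[C@H]1CC[C@H](C(=C)C(=O)O)OC1 | target

Total step count: 11
Longest linear sequence: 8 steps (steps 1, 2, 3, 4, 5, 6, 10, 11)

Steps most likely to fail

Step 4. Intermolecular oxetane opening (oligomer formation) may outrun the ring closure, or the substrate alone may discriminate too little between the two diastereotopic CH2 groups. The fallback sets out from 6 and moves the stereocontrol at C5 from the substrate to an external catalyst, closing the same O–CH2 bond in a separate SN2 step.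
- The hydroxyl of 6 would be silylated (Me3SiCl, imidazole, CH2Cl2) to methyl (3R)-2-methylidene-5-(oxetan-3-yl)-3-(trimethylsilyloxy)pentanoate F1.
- The oxetane would then be opened with Me3SiBr under a chiral squaramide hydrogen-bond-donor catalyst (a known enantioselective bromide opening of 3-substituted oxetanes). The catalyst enantiomer is chosen so that bromide enters the CH2 that is to become C6, giving methyl (3R,5R)-6-bromo-2-methylidene-3-(trimethylsilyloxy)-5-[(trimethylsilyloxy)methyl]hexanoate F2.
- Bu4NF in THF at 0 °C would remove both silyl groups to methyl (3R,5R)-6-bromo-3-hydroxy-5-(hydroxymethyl)-2-methylidenehexanoate F3 in the flask. Its secondary alkoxide should close the oxane by Williamson etherification (6-exo-tet, faster than 4-exo return to the oxetane), and the route is rejoined at 7.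

Step 8. Facial selectivity at the unbranched aldehyde may be insufficient or of the wrong sense, and the terminal alkyne may be consumed by the alkenylnickel species. The fallback sets out from 12 and 13 and separates C–C bond formation from stereocontrol.
- A ligand-free Nozaki–Hiyama–Kishi coupling (CrCl2 in excess, NiCl2 cat., DMF) would give racemic 10-methyl-6-methylideneundec-9-en-1-yn-5-ol F4.
- Dess–Martin oxidation would give 10-methyl-6-methylideneundec-9-en-1-yn-5-one F5.
- Corey–Bakshi–Shibata reduction ((S)-2-methyl-oxazaborolidine, catecholborane, PhMe, −78 °C), with the α-branched alkenyl group as the large substituent, should deliver the (5R)-alcohol and rejoin the route at 14.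

Step 2. Turnover with the unbranched aldehyde may be slow and product may be lost into the dioxanone pathway, which lowers conversion and can erode enantiomeric purity. The fallback sets out from 3 and replaces asymmetric catalysis by enzymatic resolution.
- DABCO-promoted Morita–Baylis–Hillman reaction with methyl acrylate would give racemic methyl 3-hydroxy-2-methylidene-5-(oxetan-3-yl)pentanoate F6.
- Acetylation (AcCl, pyridine, 0 °C) would give racemic methyl 3-acetyloxy-2-methylidene-5-(oxetan-3-yl)pentanoate F7.
- Hydrolysis with Burkholderia cepacia lipase (phosphate buffer pH 7, MTBE) would be stopped near half conversion. By the empirical size rule for lipases, with the acrylate unit as the large group, the (3R)-acetate is expected to be hydrolysed, leaving methyl (3S)-3-acetyloxy-2-methylidene-5-(oxetan-3-yl)pentanoate F8; the sense is to be verified by MTPA ester analysis.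
- The route is rejoined at 6, and step 3 is then not needed.

Further compounds
F1 | step 4 | methyl (3R)-2-methylidene-5-(oxetan-3-yl)-3-(trimethylsilyloxy)pentanoate | COC(=O)C(=C)[C@H](O[Si](C)(C)C)CCC1COC1
F2 | step 4 | methyl (3R,5R)-6-bromo-2-methylidene-3-(trimethylsilyloxy)-5-[(trimethylsilyloxy)methyl]hexanoate | C[Si](C)(C)OC[C@H](CBr)CC[C@H](C(=C)C(=O)OC)O[Si](C)(C)C
F3 | step 4 | methyl (3R,5R)-6-bromo-3-hydroxy-5-(hydroxymethyl)-2-methylidenehexanoate | OC[C@H](CBr)CC[C@H](C(=C)C(=O)OC)O
F4 | step 8 | racemic 10-methyl-6-methylideneundec-9-en-1-yn-5-ol | C=C(CCC=C(C)C)C(O)CCC#C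
F5 | step 8 | 10-methyl-6-methylideneundec-9-en-1-yn-5-one | C=C(CCC=C(C)C)C(=O)CCC#C
F6 | step 2 | racemic methyl 3-hydroxy-2-methylidene-5-(oxetan-3-yl)pentanoate | COC(=O)C(=C)C(O)CCC1COC1
F7 | step 2 | racemic methyl 3-acetyloxy-2-methylidene-5-(oxetan-3-yl)pentanoate | COC(=O)C(=C)C(OC(C)=O)CCC1COC1
F8 | step 2 | methyl (3S)-3-acetyloxy-2-methylidene-5-(oxetan-3-yl)pentanoate | COC(=O)C(=C)[C@@H](OC(C)=O)CCC1COC1
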